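(The numbers in the tables were generated by integration on assumed constants; the scatter is artificial.)

Target was what I wanted from Monday's flask, and the decision was whether to leave that flask alone at 4.0 h or spend something on it.

the same everywhere: starting material 0.10 M
- Monday's: coupling partner 0.20 M; free catalyst 5 mM; temperature 60 °C; the very flask that is asked about, followed so far
- Thursday's: coupling partner 0.10 M; free catalyst 5 mM; temperature 45 °C; run made earlier
- flask: coupling partner 0.200 M; free catalyst 5.0 mM; temperature 60 °C; time 4.0 h

| run | time / h | target / % | starting material / % |
|---|---|---|---|
| Monday's | 0.500 | 30.4 | 50.5 |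
| Monday's | 1.00 | 53.5 | 7.5 |
| Monday's | 1.33 | 55.7 | 0 |
| Monday's | 2.00 | 58.7 | 0 |
| Monday's | 2.50 | 57.9 | 0 |
| Thursday's | 0.500 | 6.2 | 87.7 |
| Thursday's | 1.00 | 13.8 | 78.4 |
| Thursday's | 2.00 | 21.7 | 62.0 |
| Thursday's | 3.00 | 29.9 | 46.3 |

(standard deviation of a reading: 1 percentage point)

- beta: change nothing and wait 2.0 h more
- zeta: at 4.0 h add free catalyst, 100 % of the amount charged, then wait 2.0 h
- alpha: at 4.0 h take out 90 % of the by-product then present, then wait 2.0 h
- eta: at 4.0 h add coupling partner, 100 % of the amount charged, then wait 2.0 h
- epsilon: at 4.0 h raise the temperature by 10 K, then wait 2.0 h

- target, in percent of the starting material first charged, at 4.0 h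
- the remedy with the largest gain of target, or "none" below 2 percentage points (beta / zeta / alpha / eta / epsilon / none)
- target present, in percent of the starting material first charged, after beta
- target present, in percent of the starting material first charged, after epsilon

- additions leave the volume as it is

At the early end I drew a straight line through Monday's first reading: starting material had lost 49.5 % of its charge in 0.500 h. That line put the run-out near 1.01 h, an estimate less than 4.0 h, and the reading at 1.33 h stood at 0 %. At the late end, Monday's last readings of target averaged 57.4 %. I called this s, the target formed per starting material consumed, or yield on converted starting material.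

To join the ends I reckoned the same ratio at partial conversion: 57.8 % at 1.00 h on Monday and 55.7 % at 3.00 h on Thursday. I kept s for the whole course, so my figure for Monday's flask at 4.0 h was s itself. With starting material read at 0 % and the estimated run-out before 4.0 h, I expected no starting material for added free catalyst or coupling partner to convert, so I left both out of the next step. Yet a flat s could be a fixed split or a balance with something unmeasured, and I could not tell the two apart from these readings, so I kept the rise of 10 K as the test, without a number on it.

The forecast gave 57.7 %, 57.6 % after beta and 57.3 % after epsilon, and chose none, saying “Nothing gains 2 points, so the answer is none”.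

The simulation gave 56.4 % at 4.0 h, 1 percentage point below s, and 56.4 % after beta. The best remedy was epsilon, with 64.0 % and a gain of 7.6 points. At 4.0 h Monday's flask held 42.3 % isomer of the product, which exchanges with target at a relaxation half-life, by that step alone, of 0.0778 h, short against 4.0 h.

    catalyst intermediate C ⇌ free catalyst + target (K = 0.160 M, k = 0.0122 /s, Ea = 99.0 kJ/mol, ΔH = 8.00 kJ/mol)
    coupling partner + catalyst intermediate A ⇌ catalyst intermediate B (K = 8.74 /M, k = 0.112 /M/s, Ea = 57.0 kJ/mol, ΔH = −30.0 kJ/mol)
    catalyst intermediate B → by-product + catalyst intermediate C (k = 0.0299 /s, Ea = 90.0 kJ/mol)
    target ⇌ isomer of the product (K = 0.750, k = 0.00106 /s, Ea = 110 kJ/mol, ΔH = −31.0 kJ/mol)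
    starting material + free catalyst → catalyst intermediate A (k = 10.7 /M/s, Ea = 49.0 kJ/mol)
    (constants at 60 °C)

With starting material at 0 % in Monday's flask, its ratio s is the target present, 64.0 % after epsilon. In the neighbour flask with 0.050 M of coupling partner, the limiting reagent there with 0.57 % of its own charge left, the value of s read on Monday times 0.500 equivalents gives 28.7 %, and that flask held 28.4 % target.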